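**Retrosynthetic overview**

1. The only ring, the six-membered carbocycle (C1 = ketone next to the carbinol, C2 = acyl-bearing carbon, C3 = enol carbon, C4 and C5 = methylenes, C6 = carbinol), is closed last. A one-flask [5+1] double C-acylation joins (8E,10E)-nonadeca-8,10-dien-2-one to (R)-5-oxotetrahydrofuran-2-carbonyl chloride.
2. Enabling feature: C2 carries three acyl carbons (ring C1, ring C3 and the side-chain ketone carbon), so it can be the methyl carbon of a methyl ketone, and the arc C3–C4–C5–C6(O)–C1 is (R)-2-hydroxyglutaric acid. In its γ-lactone the C6 oxygen is bonded to C3 (an oxolan-2-one ring that is not in the target); this bond protects the hydroxyl, carries the C6 stereocentre from the chiral pool, and is cleaved in the ring closure to set the 6-OH free.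
3. Both glutarate carbonyls end on C2, so it does not matter which is attacked first; the trione enolate is the thermodynamic sink and no protecting group is used.
4. The methyl ketone comes from an acetoacetic ester synthesis on (5E,7E)-1-chlorohexadeca-5,7-diene; the (E,E)-diene comes from a Suzuki–Miyaura coupling of (E)-1-iododec-1-ene (from dec-1-yne) with the (E)-alkenylboronate of 6-chlorohex-1-yne.
5. Ring order: the temporary oxolanone ring is bought with the lactone acid; the carbocycle is formed in the final step at the expense of that ring.

Key step: step 7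

Remark: the target is drawn as one enol tautomer of an enolised 2-acylcyclohexane-1,3-dione; the tautomers interconvert freely, so the route aims at the trione with (R) configuration at C6 and does not try to fix the enol position.

**Step 1**
Reactants: 1 dec-1-yne
Product: 3 (E)-1-iododec-1-ene, via alkenylalane 2 (not isolated)
Conditions: i-Bu2AlH (1.0 equiv), hexane, 50 °C; then I2, THF, −50 °C → rt
Reagents that add atoms: iodine, II
Why: Hydroalumination–iodination: syn addition of Al–H across the terminal alkyne puts aluminium on C1 and gives the (E)-alkenylalane 2, whose C–Al bond is cleaved by iodine with retention, so the (E)-iodide should result.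

**Step 2**
Reactants: 4 6-chlorohex-1-yne
Product: 5 2-[(E)-6-chlorohex-1-en-1-yl]-4,4,5,5-tetramethyl-1,3,2-dioxaborolane
Conditions: pinacolborane (1.1 equiv), Cp2Zr(H)Cl (5 mol %), Et3N (10 mol %), neat, 60 °C
Reagents that add atoms: pinacolborane, [H]B1OC(C)(C)C(C)(C)O1
Why: Catalysed alkyne hydroboration: syn, anti-Markovnikov addition of B–H should give only the (E)-alkenylboronate, and the primary chloride is inert to the borane and to the zirconium hydride catalyst.

**Step 3**
Reactants: 3 (E)-1-iododec-1-ene and 5 2-[(E)-6-chlorohex-1-en-1-yl]-4,4,5,5-tetramethyl-1,3,2-dioxaborolane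
Product: 6 (5E,7E)-1-chlorohexadeca-5,7-diene
Conditions: Pd(PPh3)4 (5 mol %), K3PO4 (3 equiv), THF–H2O (4:1), degassed, 60 °C
Reagents that add atoms: none
Why: Suzuki–Miyaura coupling: oxidative addition of the alkenyl iodide to zerovalent palladium, transmetalation of the alkenylboronate and reductive elimination all retain alkene geometry, so two (E)-partners should give the (E,E)-diene, while the unactivated C–Cl bond does not add to this catalyst.

**Step 4**
Reactants: 6 (5E,7E)-1-chlorohexadeca-5,7-diene and 7 ethyl acetoacetate sodium salt (1.5 equiv)
Product: 8 ethyl (7E,9E)-2-acetyloctadeca-7,9-dienoate (racemic at C2)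
Conditions: NaI (20 mol %), EtOH, reflux
Reagents that add atoms: none
Why: Acetoacetic ester alkylation: iodide catalysis (Finkelstein exchange in the flask) turns the primary chloride into the iodide, which the stabilised enolate displaces at carbon by SN2 in the protic solvent; the new C2 stereocentre forms racemic and is destroyed in step 5.

**Step 5**
Reactants: 8 ethyl (7E,9E)-2-acetyloctadeca-7,9-dienoate
Product: 10 (8E,10E)-nonadeca-8,10-dien-2-one, via keto acid 9 (not isolated)
Conditions: NaOH (2 M aq, 1.5 equiv), EtOH, rt; then HCl (2 M aq) to pH 2, 50 °C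
Reagents that add atoms: none
Why: Ketonic hydrolysis of the acetoacetic ester synthesis: saponification gives β-keto acid 9, which should lose CO2 through a cyclic six-membered transition state on gentle warming, under conditions that leave the unactivated conjugated diene alone.

**Step 6**
Reactants: 11 (R)-5-oxotetrahydrofuran-2-carboxylic acid
Product: 12 (R)-5-oxotetrahydrofuran-2-carbonyl chloride
Conditions: (COCl)2 (1.3 equiv), DMF (cat.), CH2Cl2, 0 °C → rt; evaporate, use crude
Reagents that add atoms: oxalyl chloride, ClC(=O)C(Cl)=O
Why: Acid chloride formation through the catalytic chloroiminium (Vilsmeier-type) species under base-free conditions, so the α-acyloxy stereocentre is not enolised and the lactone is untouched.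

**Step 7**
Reactants: 10 (8E,10E)-nonadeca-8,10-dien-2-one and 12 (R)-5-oxotetrahydrofuran-2-carbonyl chloride
Product: 16 (6R)-3,6-dihydroxy-2-[(7E,9E)-octadeca-7,9-dienoyl]cyclohex-2-en-1-one, via lithium enolate 13 (not isolated), via diketone lactone 14 (not isolated), via hydroxy diketo ester 15 (not isolated)
Conditions: LiN(SiMe3)2 (2.2 equiv), THF–toluene, −78 °C, add 10; then 12 (1.1 equiv), −78 °C; then MeOH, NaOMe (20 mol %), −78 → 45 °C; then HCl (1 M aq), 0 °C
Reagents that add atoms: none
Why: Proposed new method: the methyl-side lithium enolate 13 is C-acylated at the acyl chloride of 12 to give diketone 14, held as its diketonate by the second equivalent of base; methoxide then opens the γ-lactone reversibly to hydroxy ester 15 (which avoids a strained 7-oxabicyclo[2.2.1]heptane tetrahedral intermediate), the diketonate carbon C2 attacks the C3 methyl ester and expels methoxide, and the trione is deprotonated at once to a stabilised enolate that drains every equilibrium before acid work-up gives 16. The closest known reaction types are the crossed Claisen acylation of a ketone enolate with an acid chloride and the Dieckmann-type (Lacey–Dieckmann) C-acylation of a β-dicarbonyl anion by a tethered ester; what is new is the γ-lactone as latent ester, whose leaving alkoxide becomes the free C6 hydroxyl, so that the hydroxy acid needs no protecting group. The carbocycle closes by 6-exo-trig attack of C2 on C3 after the C2–C1 bond has been made intermolecularly, and the oxolanone ring is opened in the same operation. No new stereocentre is formed: C6 comes from 11 with its four bonds untouched and is shielded from enolisation because the adjacent C1 carbonyl belongs to a diketonate or trionate anion from the moment it exists. The step needs methyl- over methylene-side enolisation of 10 (bulky amide base at −78 °C, ketone added to the base), C- over O-acylation (lithium counter-ion and low temperature; any enol ester or enol lactone from O-acylation is returned by methoxide) and attack at the acyl chloride before the lactone (secured by the reactivity gap), but no choice between the two glutarate carbonyls, since both end on C2. A methylene-side by-product cannot form a stabilised trionate, so it should be separable from 16, the only strong vinylogous acid in the mixture.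

**Compound list**

1 | dec-1-yne | CCCCCCCCC#C | starting material
2 | (E)-dec-1-en-1-yl(diisobutyl)alane | CCCCCCCC/C=C/[Al](CC(C)C)CC(C)C | intermediate
3 | (E)-1-iododec-1-ene | CCCCCCCC/C=C/I | intermediate
4 | 6-chlorohex-1-yne | ClCCCCC#C | starting material
5 | 2-[(E)-6-chlorohex-1-en-1-yl]-4,4,5,5-tetramethyl-1,3,2-dioxaborolane | ClCCCC/C=C/B1OC(C)(C)C(C)(C)O1 | intermediate
6 | (5E,7E)-1-chlorohexadeca-5,7-diene | ClCCCC/C=C/C=C/CCCCCCCC | intermediate
7 | ethyl acetoacetate sodium salt | CCOC(=O)C=C(C)[O-].[Na+] | starting material
8 | ethyl (7E,9E)-2-acetyloctadeca-7,9-dienoate (racemic at C2) | CCCCCCCC/C=C/C=C/CCCCC(C(C)=O)C(=O)OCC | intermediate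
9 | (7E,9E)-2-acetyloctadeca-7,9-dienoic acid (racemic at C2) | CCCCCCCC/C=C/C=C/CCCCC(C(C)=O)C(=O)O | intermediate
10 | (8E,10E)-nonadeca-8,10-dien-2-one | CCCCCCCC/C=C/C=C/CCCCCC(C)=O | intermediate
11 | (R)-5-oxotetrahydrofuran-2-carboxylic acid | OC(=O)[C@H]1CCC(=O)O1 | starting material
12 | (R)-5-oxotetrahydrofuran-2-carbonyl chloride | ClC(=O)[C@H]1CCC(=O)O1 | intermediate
13 | lithium (8E,10E)-nonadeca-1,8,10-trien-2-olate | CCCCCCCC/C=C/C=C/CCCCCC(=C)[O-].[Li+] | intermediate
14 | (R)-5-[(9E,11E)-3-oxoicosa-9,11-dienoyl]dihydrofuran-2(3H)-one | CCCCCCCC/C=C/C=C/CCCCCC(=O)CC(=O)[C@H]1CCC(=O)O1 | intermediate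
15 | methyl (4R,13E,15E)-4-hydroxy-5,7-dioxotetracosa-13,15-dienoate | CCCCCCCC/C=C/C=C/CCCCCC(=O)CC(=O)[C@H](O)CCC(=O)OC | intermediate
16 | (6R)-3,6-dihydroxy-2-[(7E,9E)-octadeca-7,9-dienoyl]cyclohex-2-en-1-one | CCCCCCCC/C=C/C=C/CCCCCC(=O)C1=C(O)CC[C@@H](O)C1=O | target

**Step count and risks**

Total step count: 7. Longest linear sequence: 5 steps (steps 1, 3, 4, 5 and 7, from dec-1-yne).

Steps most likely to fail:

1. Step 7. The lactone-opening and ring-closing relay may stall at the diketonate stage, the transient open-chain hydroxy diketone may cyclodehydrate to a furanone on acidification, and enolisation of the ketone on its methylene side would divert material. The fallback uses known Claisen and Dieckmann chemistry on a protected open chain; it sets out from 11 and 10 and comes back to the route at 16. Acid-catalysed methanolysis of 11 (MeOH, cat. HCl, rt) should give dimethyl (R)-2-hydroxypentanedioate F1, which is silylated at once (TBSOTf, 2,6-lutidine, CH2Cl2) to dimethyl (R)-2-[(tert-butyldimethylsilyl)oxy]pentanedioate F2, so that the open chain cannot relactonise. Lithium enolate 13, made from 10 as in step 7, is then acylated with F2 in a crossed Claisen condensation (THF, −78 → 0 °C). Attack should fall mainly on the more electrophilic α-silyloxy ester and give methyl (4R,13E,15E)-4-[(tert-butyldimethylsilyl)oxy]-5,7-dioxotetracosa-13,15-dienoate F3, beside the regioisomer from attack at the other ester, methyl (2R,13E,15E)-2-[(tert-butyldimethylsilyl)oxy]-5,7-dioxotetracosa-13,15-dienoate F4. NaOMe in MeOH at rt should close both by Dieckmann condensation to the same silyl ether, (6R)-6-[(tert-butyldimethylsilyl)oxy]-3-hydroxy-2-[(7E,9E)-octadeca-7,9-dienoyl]cyclohex-2-en-1-one F5, and HF·pyridine in THF then removes the silyl group to reach 16.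

2. Step 4. Substitution at the primary chloride may be slow, and the product may be alkylated a second time or the enolate alkylated at oxygen. The fallback replaces the acetoacetic ester synthesis by an azaenolate monoalkylation; it sets out from 6 and comes back to the route at 10, bypassing 8 and 9. Halide exchange (NaI, acetone, reflux) should give (5E,7E)-1-iodohexadeca-5,7-diene F6; lithiated acetone N,N-dimethylhydrazone (from the hydrazone and n-BuLi, THF, −78 → 0 °C) should displace the iodide once, at carbon, to give (8E,10E)-nonadeca-8,10-dien-2-one N,N-dimethylhydrazone F7; two-phase hydrolysis (aqueous oxalic acid, Et2O, rt) then releases 10.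

3. Step 1. Competing deprotonation of the terminal alkyne by the aluminium hydride and over-reduction may lower conversion, and any loss of E purity would be carried into the diene. The fallback goes through boron instead of aluminium; it sets out from 1 and comes back to the route at 3. Hydroboration with pinacolborane under the conditions of step 2 should give 2-[(E)-dec-1-en-1-yl]-4,4,5,5-tetramethyl-1,3,2-dioxaborolane F8, and iododeboronation (NaOH aq, then I2, THF, 0 °C) should replace boron by iodine with retention to give 3.

**Further compounds**

F1 | step 7 | dimethyl (R)-2-hydroxypentanedioate | COC(=O)[C@H](O)CCC(=O)OC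
F2 | step 7 | dimethyl (R)-2-[(tert-butyldimethylsilyl)oxy]pentanedioate | COC(=O)[C@H](O[Si](C)(C)C(C)(C)C)CCC(=O)OC
F3 | step 7 | methyl (4R,13E,15E)-4-[(tert-butyldimethylsilyl)oxy]-5,7-dioxotetracosa-13,15-dienoate | CCCCCCCC/C=C/C=C/CCCCCC(=O)CC(=O)[C@H](O[Si](C)(C)C(C)(C)C)CCC(=O)OC
F4 | step 7 | methyl (2R,13E,15E)-2-[(tert-butyldimethylsilyl)oxy]-5,7-dioxotetracosa-13,15-dienoate | CCCCCCCC/C=C/C=C/CCCCCC(=O)CC(=O)CC[C@@H](O[Si](C)(C)C(C)(C)C)C(=O)OC
F5 | step 7 | (6R)-6-[(tert-butyldimethylsilyl)oxy]-3-hydroxy-2-[(7E,9E)-octadeca-7,9-dienoyl]cyclohex-2-en-1-one | CCCCCCCC/C=C/C=C/CCCCCC(=O)C1=C(O)CC[C@@H](O[Si](C)(C)C(C)(C)C)C1=O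
F6 | step 4 | (5E,7E)-1-iodohexadeca-5,7-diene | ICCCC/C=C/C=C/CCCCCCCC
F7 | step 4 | (8E,10E)-nonadeca-8,10-dien-2-one N,N-dimethylhydrazone | CCCCCCCC/C=C/C=C/CCCCCC(C)=NN(C)C
F8 | step 1 | 2-[(E)-dec-1-en-1-yl]-4,4,5,5-tetramethyl-1,3,2-dioxaborolane | CCCCCCCC/C=C/B1OC(C)(C)C(C)(C)O1
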